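G, the limiting reagent, is the yardstick here: count every species as a fraction of its charge, and read what L stands at the end of each set-up.

| flask | G | Q | remark | time |
|---|---|---|---|---|
| winter | 0.083 M | 2.5 equiv | run made earlier |  |
| summer | 0.12 M | 2.5 equiv | run made earlier |  |
| noon | 0.18 M | 2.5 equiv | run made earlier |  |
| spring | 0.083 M | 5 equiv | run made earlier |  |
| elm | 0.083 M (fed, over 0.750 h) | 2.50 equiv | all but G at the start; G goes in evenly over 0.750 h, the run ends at 1.5 h | 1.5 h |
| oak | 0.083 M | 2.50 equiv | plug flow through a tube for 1.5 h, no back-mixing | 1.5 h |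
| maple | 0.083 M | 2.50 equiv | a closed flask charged with all of it at once and left for 1.5 h | 1.5 h |
| alder | 0.083 M | 2.50 equiv | one stirred flow tank at steady state, fed with the mixture as stated, mean residence time 1.5 h |  |

| run | time / min | L / % | G / % |
|---|---|---|---|
| winter | 4.00 | 0 | 91.9 |
| winter | 10.0 | 0.5 | 82.5 |
| winter | 20.0 | 1.9 | 72.5 |
| winter | 30.0 | 3.3 | 67.4 |
| winter | 40.0 | 2.5 | 63.2 |
| winter | 50.0 | 5.1 | 61.1 |
| summer | 6.00 | 1.0 | 85.6 |
| summer | 20.0 | 3.2 | 69.1 |
| summer | 30.0 | 3.6 | 64.1 |
| summer | 50.0 | 7.2 | 55.6 |
| summer | 60.0 | 7.1 | 53.8 |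
| summer | 90.0 | 11.2 | 46.5 |
| noon | 6.00 | 0.2 | 84.8 |
| noon | 20.0 | 2.8 | 66.3 |
| noon | 30.0 | 5.2 | 58.0 |
| noon | 50.0 | 10.2 | 50.2 |
| noon | 60.0 | 11.3 | 46.1 |
| noon | 90.0 | 14.2 | 37.8 |
| spring | 20.0 | 3.8 | 66.6 |
| spring | 40.0 | 6.8 | 54.3 |
| spring | 50.0 | 9.0 | 50.2 |
| spring | 80.0 | 13.5 | 41.6 |
| spring | 90.0 | 14.6 | 38.4 |

(each reading ± 0.5 percentage points)

- the stated concentrations are those of everything mixed, before any reaction; amounts are the same in each set-up
- the feed brings no volume worth counting
- the earlier runs were made in a closed, stirred flask

* the set-up with the highest amount of L at the outlet or at the end, in percent of the G put in ("none" if the first two lie within 2 percentage points) (elm / oak / maple / alder / none)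
* amount of L at the outlet or at the end, in percent of the G put in, elm
* amount of L at the outlet or at the end, in percent of the G put in, oak
* amount of L at the outlet or at the end, in percent of the G put in, maple
* amount of L at the outlet or at the end, in percent of the G put in, alder

Watch the first minutes. Winter shows G at 91.9% and L at 0% after 4.00 min, so G leaves before L appears. After 6.00 min, summer and noon hold G at 85.6% and 84.8%, which differ by 0.8 percentage points against a scatter of 0.5 points.

Then look for what is missing. After 50.0 min, winter holds G at 61.1% and L at 5.1%, so 33.8% of the charge stands in forms nobody reads. Spring, with 5 equiv on winter's G, reads L at 9.0% at that time, twice winter's.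

Towards the end, spring's time grows by a factor 4.50 and its L by 3.84, so scale L with age as a rough rule.

Now divide L at 90.0 min by the molar charge of G: summer gives 0.933 L mol⁻¹ and noon 0.789 L mol⁻¹. Call this the yield per molar, held at 2.5 equiv. It is less at noon's charge than at summer's, so run the line through both down to oak's charge: 1.02 L mol⁻¹. That gives oak and maple 8.49%, since each part of both charges ages 1.5 h. Elm's G arrives 0.375 h late on average, so scale by age to 6.36%. Alder's outflow is a mixture of ages, spread exponentially around a mean of 1.5 h, so average L over those ages instead of reading one age. Summer, noon and spring end at 90.0 min, so take my own guess past that age: let L rise in step with age up to 1.5 h and hold it flat beyond, and the average comes to 5.36%. Oak and maple tie above the other two, so expect no winner.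

The forecast reads elm 7%, oak 9.5%, maple 9.5%, alder 9.3% and best none, with the words “Oak and maple tie, so the answer is none”, and its alder is higher than mine.

The flask gives oak and maple 8.29%, elm 6.53%, alder 6.07%, and best none.

    E ⇌ L (K = 2.75, k = 0.0309 min⁻¹)
    E → J (k = 0.0135 min⁻¹)
    G + Q → E + D (k = 0.0220 L mol⁻¹ min⁻¹)
    E ⇌ X (K = 180, k = 0.0164 min⁻¹)
    G ⇌ Z (K = 0.375, k = 0.0195 min⁻¹)

At 1.50 h, oak holds Z at 21.1%, and with the path from G to Z struck out, oak gives 10.3%. Put the yield per molar on the neighbour of oak charged with 0.21 M of G, at the same equivalents and time: extending the line gives 15.0%, and that flask gives 16.3%.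

The readings are calculated on assumed constants, noise included.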